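A balance that closes in the cold is a trap: it invites me to read reacted substrate as target at any temperature. The flasks and questions were these.

| flask | substrate | coupling partner | temperature | remark | time |
|---|---|---|---|---|---|
| south | 0.0010 M | 2.1 equiv | −6 °C | run made earlier |  |
| south-west | 0.0010 M | 3.3 equiv | 35 °C | run made earlier |  |
| east | 0.0015 M | 1.5 equiv | −6 °C | run made earlier |  |
| violet | 0.0010 M | 1.50 equiv | 0 °C |  | 6.0 min |
| grey | 0.0010 M | 1.50 equiv | 25 °C |  | 6.0 min |
| teal | 0.0010 M | 1.50 equiv | 50 °C |  | 6.0 min |
| green | 0.0010 M | 1.50 equiv | −25 °C |  | 6.0 min |

south run (percent of the substrate charged)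

| time / min | target / % | substrate / % |
|---|---|---|
| 0.667 | 6.6 | 93.4 |
| 1.33 | 12.4 | 87.2 |
| 2.00 | 18.0 | 82.0 |
| 3.00 | 25.9 | 74.3 |
| 4.00 | 32.0 | 68.9 |
| 5.00 | 36.4 | 62.0 |

south-west run (percent of the substrate charged)

| time / s | target / % | substrate / % |
|---|---|---|
| 10.0 | 23.0 | 72.9 |
| 15.0 | 30.7 | 64.0 |
| 20.0 | 37.8 | 55.9 |
| 30.0 | 48.2 | 44.3 |
| 50.0 | 59.8 | 28.2 |

east run (percent of the substrate charged)

| time / min | target / % | substrate / % |
|---|---|---|
| 0.417 | 4.0 | 95.2 |
| 1.33 | 13.4 | 85.4 |
| 2.00 | 19.3 | 80.7 |
| 3.00 | 26.6 | 74.4 |
| 5.00 | 36.8 | 62.4 |

(each reading ± 0.5 percentage points)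

- a reading or a percentage of target counts all its forms, free or not

- the best flask by amount of target, in percent of the substrate charged; "all alike" if 1.5 percentage points covers them all (violet / grey / teal / green / all alike)
- amount of target at the end, in percent of the substrate charged, violet
- amount of target at the end, in percent of the substrate charged, grey
- amount of target at the end, in percent of the substrate charged, teal
- amount of target at the end, in percent of the substrate charged, green

I watched the gap, the charged substrate found neither as substrate nor as target. At the last south reading, at −6 °C, it was 1.60 %, with a scatter of 0.5 percentage points on each of the two readings behind it. At the last south-west reading, at 35 °C, it was 12.0 %, larger.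

My bench rule was the pseudo-first-order one: freeze c(coupling partner) at its charge. I assumed a loss first order in substrate and free of partner, which these runs do not test. Target over gap should then stay constant along a run. In the south-west run it read 5.61 at 10.0 s and 4.98 at 50.0 s, steady enough for me to freeze it.

Dividing by the partner charge gave a selectivity factor of 1.51 /mM at 35 °C and 10.8 /mM at −6 °C, the second a weak reading. I took its logarithm as straight in temperature and multiplied by the flask's partner charge. That gave the branch ratio ρ, target made per substrate lost otherwise, for grey: 3.66. For teal it gave 1.10. The south-west run had 44.3 % substrate left after 30.0 s, and teal runs 12.0 times as long, so I took teal's substrate as consumed and committed to about 52.4 % target there.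

The rule's border is the ratio of substrate to partner. At 1.50 equiv full conversion takes 66.7 % of the partner charge, more than the 30.3 % of the south-west run, so c(coupling partner) cannot be taken as frozen at its charge late in these flasks.

The forecast named grey best, with 40 % in violet, 69 % in grey, 60 % in teal and 10.3 % in green, and said of the loss: “Its dependence on partner is unknown, which is the main uncertainty.”

The flasks gave 41.0 % in violet, 67.1 % in grey, 44.5 % in teal and 10.9 % in green, crystals counted, so grey came out best. In grey the rate ratio of the target step to the side-product step went from 6.7 at the start to 4.5 at 1.10 min, so it did not stay frozen. At 6.00 min grey's target over side product stood at 3.96 beside my ρ of 3.66, and teal's at 0.803 beside 1.10.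

    substrate + coupling partner → target (k = 18.0 /M/s, Ea = 39.0 kJ/mol)
    substrate → side product (k = 0.0230 /s, Ea = 95.0 kJ/mol)
    crystals ⇌ target, rate k3*(cs3 - [target]) while solid is left; crystals form when [target] > cs3 (solubility = 0.340 mM, k = 2.80 /s)
    2 coupling partner → homo dimer (k = 3.70 /M/s, Ea = 46.0 kJ/mol)
    (constants at 50 °C)

A repeat of grey with 6.0 × 10⁻⁴ M substrate, same equivalents and time, has its partner charge scaled with the substrate, so ρ becomes 2.20. That flask gave 56.1 % target against 20.8 % side product, a ratio of 2.70.

The earlier runs and the new flask come from a simulation from invented constants, and the scatter is random.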